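**Retrosynthetic overview**
- The C8 ester is attached last to the 8-hydroxy core, using silyl-protected (E)-4-hydroxy-2-methylbut-2-enoic acid.
- The oxa-bridge (C1–O–C4 hemiketal) and the 5E enol-lactone olefin come from one base-triggered cascade on a 4,5-epoxy-1-oxo-germacr-7(11)-en-12,6-olide; the epoxide oxygen, set on C4 by Sharpless epoxidation, ends up as the bridge oxygen.
- The ten-membered carbocycle and the butenolide form together: a Ni/Cr alkenyl iodide–aldehyde ring closure (C6–C7), then lactonisation in the flask.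
- The open chain comes from geraniol (C1–C6, C15), a crotyl unit (C8–C10, C14), methyl propiolate and formaldehyde (C7, C11–C13).
- Ring order: carbocycle and butenolide (step 11), then the oxolane hemiketal bridge (step 12).

Assumption: (R)-SEGPHOS (step 3) and (R,R)-ProPhenol (step 6) stand for whichever ligand enantiomer delivers 10R and 8S; the mirror-image ligand is used if the facial sense is the opposite one (step 9 follows the established geraniol rule).

Atom numbers C1–C15 are germacrane numbers of the target.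

**Step 1**
Reactants: 1 geraniol
Product: 2 tert-butyl{[(2E)-3,7-dimethylocta-2,6-dien-1-yl]oxy}dimethylsilane
Conditions: TBSCl, imidazole, DMF, 23 °C
Reagents that add atoms: tert-butyldimethylsilyl chloride, CC(C)(C)[Si](C)(C)Cl
Why: Standard silylation of the primary allylic alcohol; the ether masks the future C6 oxygen until step 8.

**Step 2**
Reactants: 2 tert-butyl{[(2E)-3,7-dimethylocta-2,6-dien-1-yl]oxy}dimethylsilane
Product: 4 (4E)-6-[(tert-butyldimethylsilyl)oxy]-4-methylhex-4-enal, via ozonide 3 (not isolated)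
Conditions: O3 (1.0 equiv, Sudan red 7B end point), CH2Cl2, −78 °C; then Me2S, −78 → 23 °C
Reagents that add atoms: ozone, [O-][O+]=O
Why: Site-selective ozonolysis: the electron-rich terminal trisubstituted alkene reacts before the alkene deactivated by the allylic silyloxy group, giving the C1 aldehyde.

**Step 3**
Reactants: 4 (4E)-6-[(tert-butyldimethylsilyl)oxy]-4-methylhex-4-enal
Product: 5 (3R,4S,7E)-9-[(tert-butyldimethylsilyl)oxy]-3,7-dimethylnona-1,7-dien-4-ol
Conditions: [Ir(cod)Cl]2 (2.5 mol %), (R)-SEGPHOS (5 mol %), 4-cyano-3-nitrobenzoic acid (10 mol %), Cs2CO3 (20 mol %), but-3-en-2-yl acetate, i-PrOH, THF, 90 °C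
Reagents that add atoms: but-3-en-2-yl acetate, CC(OC(C)=O)C=C
Why: Iridium-catalysed transfer-hydrogenative carbonyl crotylation (Krische); the chiral π-crotyl iridium complex adds through a closed chair transition state to give the anti adduct and sets C10 as R (the C1 carbinol is oxidised in step 5).

**Step 4**
Reactants: 5 (3R,4S,7E)-9-[(tert-butyldimethylsilyl)oxy]-3,7-dimethylnona-1,7-dien-4-ol
Product: 7 (3R,4S,7E)-9-[(tert-butyldimethylsilyl)oxy]-3,7-dimethylnon-7-ene-1,4-diol, via bis-boryl adduct 6 (not isolated)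
Conditions: 9-BBN (2.2 equiv), THF, 0 → 23 °C; then NaOH, H2O2, 0 °C
Reagents that add atoms: hydrogen peroxide, OO
Why: Hydroboration–oxidation; 9-BBN takes only the monosubstituted vinyl group (anti-Markovnikov) and leaves the trisubstituted alkene, giving the C8 primary alcohol.

**Step 5**
Reactants: 7 (3R,4S,7E)-9-[(tert-butyldimethylsilyl)oxy]-3,7-dimethylnon-7-ene-1,4-diol
Product: 8 (3R,7E)-9-[(tert-butyldimethylsilyl)oxy]-3,7-dimethyl-4-oxonon-7-enal
Conditions: (COCl)2, DMSO, CH2Cl2, −78 °C; Et3N, −78 → −20 °C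
Reagents that add atoms: none
Why: Swern oxidation of both alcohols at once; activating both hydroxyls before the base is added avoids lactol and lactone formation from the 1,4-diol, and the cold, brief amine treatment does not epimerise C10.

**Step 6**
Reactants: 8 (3R,7E)-9-[(tert-butyldimethylsilyl)oxy]-3,7-dimethyl-4-oxonon-7-enal
Product: 9 methyl (4S,6R,10E)-12-[(tert-butyldimethylsilyl)oxy]-4-hydroxy-6,10-dimethyl-7-oxododec-10-en-2-ynoate
Conditions: methyl propiolate, Me2Zn, (R,R)-ProPhenol (20 mol %), Ph3P=O (20 mol %), toluene, 4 °C; aq. NH4Cl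
Reagents that add atoms: methyl propiolate, COC(=O)C#C
Why: ProPhenol/zinc-catalysed asymmetric alkynylation (Trost); the zinc acetylide adds only to the aldehyde and the catalyst sets C8 as S.

**Step 7**
Reactants: 9 methyl (4S,6R,10E)-12-[(tert-butyldimethylsilyl)oxy]-4-hydroxy-6,10-dimethyl-7-oxododec-10-en-2-ynoate
Product: 11 methyl (2Z,4S,6R,10E)-2-(acetoxymethyl)-12-[(tert-butyldimethylsilyl)oxy]-4-hydroxy-3-iodo-6,10-dimethyl-7-oxododeca-2,10-dienoate, via iodo diol 10 (not isolated)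
Conditions: MgI2, CH2Cl2, −20 °C; monomeric CH2O, −20 → 0 °C; then AcCl, 2,4,6-collidine, −78 °C
Reagents that add atoms: magnesium iodide, [Mg+2].[I-].[I-]; formaldehyde, C=O; acetyl chloride, CC(=O)Cl
Why: β-Iodo Baylis–Hillman-type (halo-aldol) reaction: iodide adds 1,4 to the ynoate and the magnesium allenolate is hydroxymethylated at C11 from the side of the Mg-bound C8 hydroxyl, which puts iodine cis to the ester (2Z); the new primary alkoxide is then acetylated selectively.

**Step 8**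
Reactants: 11 methyl (2Z,4S,6R,10E)-2-(acetoxymethyl)-12-[(tert-butyldimethylsilyl)oxy]-4-hydroxy-3-iodo-6,10-dimethyl-7-oxododeca-2,10-dienoate
Product: 12 methyl (2Z,4S,6R,10E)-2-(acetoxymethyl)-4,12-dihydroxy-3-iodo-6,10-dimethyl-7-oxododeca-2,10-dienoate
Conditions: HF·pyridine, pyridine, THF, 0 °C
Reagents that add atoms: none
Why: Fluoride desilylation of the primary allylic silyl ether; acetate, alkenyl iodide and ketone are untouched.

**Step 9**
Reactants: 12 methyl (2Z,4S,6R,10E)-2-(acetoxymethyl)-4,12-dihydroxy-3-iodo-6,10-dimethyl-7-oxododeca-2,10-dienoate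
Product: 13 methyl (2Z,4S,6R)-2-(acetoxymethyl)-4-hydroxy-9-[(2R,3R)-3-(hydroxymethyl)-2-methyloxiran-2-yl]-3-iodo-6-methyl-7-oxonon-2-enoate
Conditions: Ti(Oi-Pr)4 (20 mol %), D-(−)-diethyl tartrate (24 mol %), t-BuOOH, 4 Å molecular sieves, CH2Cl2, −20 °C
Reagents that add atoms: tert-butyl hydroperoxide, CC(C)(C)OO
Why: Katsuki–Sharpless asymmetric epoxidation; with D-(−)-tartrate the (E)-3,3-disubstituted allylic alcohol gives the (R,R)-epoxide as geraniol does, which sets C4 (R) through a C–O bond that is kept to the target; the electron-poor iodo-enoate is inert.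

**Step 10**
Reactants: 13 methyl (2Z,4S,6R)-2-(acetoxymethyl)-4-hydroxy-9-[(2R,3R)-3-(hydroxymethyl)-2-methyloxiran-2-yl]-3-iodo-6-methyl-7-oxonon-2-enoate
Product: 14 methyl (2Z,4S,6R)-2-(acetoxymethyl)-9-[(2R,3S)-3-formyl-2-methyloxiran-2-yl]-4-hydroxy-3-iodo-6-methyl-7-oxonon-2-enoate
Conditions: TEMPO (10 mol %), PhI(OAc)2, CH2Cl2, 23 °C
Reagents that add atoms: none
Why: Oxoammonium (TEMPO) oxidation is selective for the primary alcohol over the hindered secondary C8 hydroxyl and gives the epoxy aldehyde without epimerisation.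

**Step 11**
Reactants: 14 methyl (2Z,4S,6R)-2-(acetoxymethyl)-9-[(2R,3S)-3-formyl-2-methyloxiran-2-yl]-4-hydroxy-3-iodo-6-methyl-7-oxonon-2-enoate
Product: 16 (4R,5R,8S,10R)-13-acetoxy-4,5-epoxy-8-hydroxy-1-oxogermacr-7(11)-en-12,6-olide (C6 epimers), via hydroxy ester 15 (not isolated)
Conditions: CrCl2 (10 equiv), NiCl2 (1 mol %), DMSO–THF, 23 °C, 2 mM, slow addition; then PPTS, CH2Cl2
Reagents that add atoms: none
Why: Intramolecular Nozaki–Hiyama–Kishi reaction closes the ten-membered ring at C6–C7 with retention of olefin geometry, so the new C6 alkoxide sits cis to the ester and lactonises to the butenolide; the C6 configuration is irrelevant because C6 becomes sp2 in step 12.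

**Step 12**
Reactants: 16 (4R,5R,8S,10R)-13-acetoxy-4,5-epoxy-8-hydroxy-1-oxogermacr-7(11)-en-12,6-olide (C6 epimers)
Product: 18 (1S,4R,5E,8S,10R)-13-acetoxy-1,8-dihydroxy-1,4-epoxygermacra-5,7(11)-dien-12,6-olide, via hydroxy ketone 17 (not isolated)
Conditions: DBU (0.3 equiv), MeCN, 0 → 23 °C
Reagents that add atoms: none
Why: Proposed new method: DBU removes the acidic γ-proton H-6 of the butenolide to give a 2-oxidofuran, which opens the adjacent epoxide at C5–O by vinylogous E1cB, forming the C5=C6 ylidene and a C4 tertiary alkoxide with retention at C4; the alkoxide then adds across the ring to the C1 ketone, and because only the ring-cis (5E) olefin lets O4 reach C1, the bridge fixes C1 as S. The closest known reactions are base eliminations of γ-(1-sulfonyloxyalkyl)butenolides to γ-ylidenebutenolides, DBU isomerisation of β,γ-epoxy carbonyl compounds to γ-hydroxy enones, and the acid-induced rearrangement of natural 1-oxo-4,5-epoxygermacranolides.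

**Step 13**
Reactants: 19 [(tert-butyldimethylsilyl)oxy]acetaldehyde
Product: 20 ethyl (2E)-4-[(tert-butyldimethylsilyl)oxy]-2-methylbut-2-enoate
Conditions: Ph3P=C(CH3)CO2Et, CH2Cl2, 23 °C
Reagents that add atoms: ethyl 2-(triphenylphosphoranylidene)propanoate, CCOC(=O)C(C)=P(c1ccccc1)(c1ccccc1)c1ccccc1
Why: Wittig olefination with a stabilised ylide gives the (E)-trisubstituted enoate of the side chain.

**Step 14**
Reactants: 20 ethyl (2E)-4-[(tert-butyldimethylsilyl)oxy]-2-methylbut-2-enoate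
Product: 21 (2E)-4-[(tert-butyldimethylsilyl)oxy]-2-methylbut-2-enoic acid
Conditions: LiOH, THF–H2O, 23 °C; then 1 M HCl to pH 4, 0 °C
Reagents that add atoms: lithium hydroxide, [Li+].[OH-]
Why: Ester saponification; the primary silyl ether survives mild base and a brief, cold, weakly acidic work-up.

**Step 15**
Reactants: 18 (1S,4R,5E,8S,10R)-13-acetoxy-1,8-dihydroxy-1,4-epoxygermacra-5,7(11)-dien-12,6-olide; 21 (2E)-4-[(tert-butyldimethylsilyl)oxy]-2-methylbut-2-enoic acid
Product: 24 (1S,4R,5E,8S,10R)-13-acetoxy-1-hydroxy-8-{[(2E)-4-hydroxy-2-methylbut-2-enoyl]oxy}-1,4-epoxygermacra-5,7(11)-dien-12,6-olide (CNP0154520.1), via mixed anhydride 22 (not isolated), via silyl ether 23 (not isolated)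
Conditions: 21, 2,4,6-Cl3C6H2COCl, Et3N, toluene, 23 °C; then 18, DMAP; then HF·pyridine, THF, 0 °C
Reagents that add atoms: none
Why: Yamaguchi esterification acylates the secondary C8 hydroxyl and not the tertiary hemiketal hydroxyl; fluoride then frees the side-chain primary alcohol without touching acetate, enol lactone or hemiketal; no stereocentre is affected.

**Compound list**
1 | geraniol, (2E)-3,7-dimethylocta-2,6-dien-1-ol | CC(C)=CCC/C(C)=C/CO | starting material
2 | tert-butyl{[(2E)-3,7-dimethylocta-2,6-dien-1-yl]oxy}dimethylsilane | CC(C)=CCC/C(C)=C/CO[Si](C)(C)C(C)(C)C | intermediate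
3 | ozonide of 2 (3,3-dimethyl-1,2,4-trioxolane at the terminal alkene) | CC1(C)OOC(CC/C(C)=C/CO[Si](C)(C)C(C)(C)C)O1 | intermediate (not isolated)
4 | (4E)-6-[(tert-butyldimethylsilyl)oxy]-4-methylhex-4-enal | O=CCC/C(C)=C/CO[Si](C)(C)C(C)(C)C | intermediate
5 | (3R,4S,7E)-9-[(tert-butyldimethylsilyl)oxy]-3,7-dimethylnona-1,7-dien-4-ol | C=C[C@@H](C)[C@@H](O)CC/C(C)=C/CO[Si](C)(C)C(C)(C)C | intermediate
6 | bis-boryl adduct of 5 (C-1 alkyl-9-BBN, O-4 borinate) | B1(C2CCCC1CCC2)CC[C@@H](C)[C@@H](OB1C2CCCC1CCC2)CC/C(C)=C/CO[Si](C)(C)C(C)(C)C | intermediate (not isolated)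
7 | (3R,4S,7E)-9-[(tert-butyldimethylsilyl)oxy]-3,7-dimethylnon-7-ene-1,4-diol | OCC[C@@H](C)[C@@H](O)CC/C(C)=C/CO[Si](C)(C)C(C)(C)C | intermediate
8 | (3R,7E)-9-[(tert-butyldimethylsilyl)oxy]-3,7-dimethyl-4-oxonon-7-enal | O=CC[C@@H](C)C(=O)CC/C(C)=C/CO[Si](C)(C)C(C)(C)C | intermediate
9 | methyl (4S,6R,10E)-12-[(tert-butyldimethylsilyl)oxy]-4-hydroxy-6,10-dimethyl-7-oxododec-10-en-2-ynoate | COC(=O)C#C[C@@H](O)C[C@@H](C)C(=O)CC/C(C)=C/CO[Si](C)(C)C(C)(C)C | intermediate
10 | methyl (2Z,4S,6R,10E)-12-[(tert-butyldimethylsilyl)oxy]-4-hydroxy-2-(hydroxymethyl)-3-iodo-6,10-dimethyl-7-oxododeca-2,10-dienoate (formed as its magnesium alkoxide) | COC(=O)/C(CO)=C(\I)[C@@H](O)C[C@@H](C)C(=O)CC/C(C)=C/CO[Si](C)(C)C(C)(C)C | intermediate (not isolated)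
11 | methyl (2Z,4S,6R,10E)-2-(acetoxymethyl)-12-[(tert-butyldimethylsilyl)oxy]-4-hydroxy-3-iodo-6,10-dimethyl-7-oxododeca-2,10-dienoate | COC(=O)/C(COC(C)=O)=C(\I)[C@@H](O)C[C@@H](C)C(=O)CC/C(C)=C/CO[Si](C)(C)C(C)(C)C | intermediate
12 | methyl (2Z,4S,6R,10E)-2-(acetoxymethyl)-4,12-dihydroxy-3-iodo-6,10-dimethyl-7-oxododeca-2,10-dienoate | COC(=O)/C(COC(C)=O)=C(\I)[C@@H](O)C[C@@H](C)C(=O)CC/C(C)=C/CO | intermediate
13 | methyl (2Z,4S,6R)-2-(acetoxymethyl)-4-hydroxy-9-[(2R,3R)-3-(hydroxymethyl)-2-methyloxiran-2-yl]-3-iodo-6-methyl-7-oxonon-2-enoate | COC(=O)/C(COC(C)=O)=C(\I)[C@@H](O)C[C@@H](C)C(=O)CC[C@@]1(C)O[C@@H]1CO | intermediate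
14 | methyl (2Z,4S,6R)-2-(acetoxymethyl)-9-[(2R,3S)-3-formyl-2-methyloxiran-2-yl]-4-hydroxy-3-iodo-6-methyl-7-oxonon-2-enoate | COC(=O)/C(COC(C)=O)=C(\I)[C@@H](O)C[C@@H](C)C(=O)CC[C@@]1(C)O[C@@H]1C=O | intermediate
15 | macrocyclic hydroxy ester, methyl (4R,5R,8S,10R)-13-acetoxy-4,5-epoxy-6,8-dihydroxy-1-oxogermacr-7(11)-en-12-oate (formed as its chromium alkoxide, C6 epimers) | COC(=O)/C(COC(C)=O)=C1/[C@@H](O)C[C@@H](C)C(=O)CC[C@@]2(C)O[C@@H]2C1O | intermediate (not isolated)
16 | (4R,5R,8S,10R)-13-acetoxy-4,5-epoxy-8-hydroxy-1-oxogermacr-7(11)-en-12,6-olide (C6 epimers) | CC(=O)OCC1=C2[C@@H](O)C[C@@H](C)C(=O)CC[C@@]3(C)O[C@@H]3C2OC1=O | intermediate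
17 | (4R,5E,8S,10R)-13-acetoxy-4,8-dihydroxy-1-oxogermacra-5,7(11)-dien-12,6-olide | CC(=O)OCC1=C2/C(=C\[C@](C)(O)CCC(=O)[C@H](C)C[C@@H]2O)OC1=O | intermediate (not isolated)
18 | (1S,4R,5E,8S,10R)-13-acetoxy-1,8-dihydroxy-1,4-epoxygermacra-5,7(11)-dien-12,6-olide | CC(=O)OCC1=C2/C(=C\[C@@]3(C)CC[C@](O)(O3)[C@H](C)C[C@@H]2O)OC1=O | intermediate
19 | [(tert-butyldimethylsilyl)oxy]acetaldehyde | O=CCO[Si](C)(C)C(C)(C)C | starting material
20 | ethyl (2E)-4-[(tert-butyldimethylsilyl)oxy]-2-methylbut-2-enoate | CCOC(=O)/C(C)=C/CO[Si](C)(C)C(C)(C)C | intermediate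
21 | (2E)-4-[(tert-butyldimethylsilyl)oxy]-2-methylbut-2-enoic acid | OC(=O)/C(C)=C/CO[Si](C)(C)C(C)(C)C | intermediate
22 | mixed anhydride of 21 with 2,4,6-trichlorobenzoic acid | O=C(OC(=O)/C(C)=C/CO[Si](C)(C)C(C)(C)C)c1c(Cl)cc(Cl)cc1Cl | intermediate (not isolated)
23 | tert-butyldimethylsilyl ether of 24 at the side-chain hydroxyl | CC(=O)OCC1=C2/C(=C\[C@@]3(C)CC[C@](O)(O3)[C@H](C)C[C@@H]2OC(=O)/C(C)=C/CO[Si](C)(C)C(C)(C)C)OC1=O | intermediate (not isolated)
24 | (1S,4R,5E,8S,10R)-13-acetoxy-1-hydroxy-8-{[(2E)-4-hydroxy-2-methylbut-2-enoyl]oxy}-1,4-epoxygermacra-5,7(11)-dien-12,6-olide (CNP0154520.1) | CC(=O)OCC1=C2/C(=C\[C@@]3(C)CC[C@](O)(O3)[C@H](C)C[C@@H]2OC(=O)/C(C)=C/CO)OC1=O | target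

**Step count and risks**
Total step count: 15. Longest linear sequence: 13 (steps 1–12, then step 15).

The three steps most likely to fail:

Step 12 (the proposed new cascade). Risks are 1,4-loss of the C13 acetate from the 2-oxidofuran, epimerisation at C10, and formation of the 5Z isomer that cannot bridge. The fallback uses known chemistry, sets out from 16 and returns at 18. LiBr/AcOH in THF opens the epoxide by SN2 at the less substituted C5, so the oxygen stays on C4 with its configuration; the freed tertiary alcohol closes onto C1 to give the bromohydrin hemiketal F6. DBU then removes HBr across C5/C6 to give 18.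

Step 11 (ten-membered ring closure with a tetrasubstituted iodo-enoate and a sensitive epoxy aldehyde). The fallback sets out from 12 and returns at 16; it closes the ring before the epoxide exists. Compound 12 is oxidised (TEMPO, PhI(OAc)2) to the enal F3. The CrCl2/NiCl2 closure on this flatter, more robust aldehyde gives the macrocyclic hydroxy ester F4 and, after lactonisation, the 4-ene butenolide F5. The epoxide is then put in under reagent control by Shi epoxidation (D-fructose-derived ketone, KHSO5, pH 10.5) to give 16.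

Step 7 (halo-aldol with formaldehyde on a 3-substituted ynoate). The 2Z geometry rests on delivery from the C8 hydroxyl; the 2E isomer would lactonise onto O8 and be lost. The fallback sets out from 9 and returns at 11; it tethers the one-carbon electrophile to O8 so the geometry is forced. Compound 9 is formylated (acetic formic anhydride, pyridine) to the formate ester F1. MgI2 then adds iodide to the ynoate and the allenolate closes onto the formyl carbon, giving the five-membered lactol F2 in which C13 is necessarily cis to C8. NaBH(OAc)3 reduces the lactol through its open hydroxy aldehyde to iodo diol 10 without touching the ketone, and AcCl/collidine gives 11.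

**Further compounds**
F1 | step 7 | methyl (4S,6R,10E)-12-[(tert-butyldimethylsilyl)oxy]-4-(formyloxy)-6,10-dimethyl-7-oxododec-10-en-2-ynoate | COC(=O)C#C[C@@H](OC=O)C[C@@H](C)C(=O)CC/C(C)=C/CO[Si](C)(C)C(C)(C)C
F2 | step 7 | methyl (5S)-5-[(2R,6E)-8-[(tert-butyldimethylsilyl)oxy]-2,6-dimethyl-3-oxooct-6-en-1-yl]-2-hydroxy-4-iodo-2,5-dihydrofuran-3-carboxylate | COC(=O)C1=C(I)[C@H](C[C@@H](C)C(=O)CC/C(C)=C/CO[Si](C)(C)C(C)(C)C)OC1O
F3 | step 11 | methyl (2Z,4S,6R,10E)-2-(acetoxymethyl)-4-hydroxy-3-iodo-6,10-dimethyl-7,12-dioxododeca-2,10-dienoate | COC(=O)/C(COC(C)=O)=C(\I)[C@@H](O)C[C@@H](C)C(=O)CC/C(C)=C/C=O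
F4 | step 11 | methyl (4E,8S,10R)-13-acetoxy-6,8-dihydroxy-1-oxogermacra-4,7(11)-dien-12-oate (C6 epimers) | COC(=O)/C(COC(C)=O)=C1/[C@@H](O)C[C@@H](C)C(=O)CC/C(C)=C/C1O
F5 | step 11 | (4E,8S,10R)-13-acetoxy-8-hydroxy-1-oxogermacra-4,7(11)-dien-12,6-olide (C6 epimers) | CC(=O)OCC1=C2[C@@H](O)C[C@@H](C)C(=O)CC/C(C)=C/C2OC1=O
F6 | step 12 | (1S,4R,5S,8S,10R)-13-acetoxy-5-bromo-1,8-dihydroxy-1,4-epoxygermacr-7(11)-en-12,6-olide (C6 epimers) | CC(=O)OCC1=C2C(OC1=O)[C@H](Br)[C@@]3(C)CC[C@](O)(O3)[C@H](C)C[C@@H]2O
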